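No rate constant of this flask is known yet; you have charges and one run, so you reason from the charges.

| flask | starting material | second substrate | enzyme | impurity | remark |
|---|---|---|---|---|---|
| theta | 0.10 M | 0.15 M | 10 µM | 8.2 µM | run made earlier |
| flask | 0.10 M | 0.100 M | 10 µM | 8.2 µM |  |

theta run (percent of the starting material charged): time / min: target / % = 2.50: 0.7; 8.00: 1.0; 12.0: 1.6; 20.0: 3.0; 30.0: 3.4; 40.0: 5.2

(scatter of a reading: 0.5 percentage points)

* apparent order in second substrate when 10 % of the starting material are converted (percent change of the rate of making target for one percent more second substrate charged)
* factor on the rate of making target when 10 % of the starting material are converted if enzyme is charged twice over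

- what was read earlier has a scatter of 0.5 percentage points, one standard deviation
- no earlier run changes the charge of enzyme; that part of a forecast is a guess
- no earlier run changes the charge of second substrate; that part of a forecast is a guess

The theta run reads 5.2 % of target at 40.0 min, but no run changes [second substrate] or [enzyme], so the order in second substrate stays a guess.

The bench rule for the enzyme is that rate goes with the charge of catalyst, which makes twice the enzyme worth a factor of 2. That rule is in doubt for this flask if impurity removes enzyme, so take the ratio 82.0 % and keep it as the poisoned share, charged [impurity] over charged [enzyme]. If each impurity takes one enzyme for good, 18.0 % of the charge is left working. Doubling the enzyme at the same charge of impurity then raises working enzyme from 1.80 µM to 11.8 µM, and if rate goes with working enzyme, that factor of 6.56 is your reckoning.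

The forecast gives an order of 0.5 and a factor of 3, saying “Weighing partial binding, I expect about 3”, which is lower than your reckoning.

The flask gives an order of −0.015, and doubled enzyme gives a factor of 6.56, close to your reckoning and higher than the forecast's.

    starting material + enzyme ⇌ complex A (K = 8.90 /M, k = 1.80 × 10⁵ /M/min)
    complex A → enzyme + target (k = 150 /min)
    second substrate + enzyme ⇌ complex B (K = 2.50 /M, k = 2.50 × 10⁵ /M/min)
    complex B → enzyme + second product (k = 12000 /min)
    enzyme + impurity → spent catalyst (k = 15000 /M/s)

In this flask, by 0.300 h, impurity stood at 0 % of its charge and spent catalyst at 82.0 % of the catalyst charged, the same as the poisoned share of 82.0 %, and it stayed at 82.0 % through 30.0 h. While second substrate lasted, with 9.89 % of its charge left at 1.50 h, the remaining catalyst made second product alongside target; the rate of making target was 0.00707 M/h at 10 % conversion, reached at 1.38 h, and target stood at 96.8 % of the starting material charged at 30.0 h.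

The readings were computed with constants of no real substance, and the scatter is random.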